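**Plan**
- Retrosynthesis: the side-chain ester C(=O)–O bond is cut first (shikonin plus 3-acetoxy-3-methylbutanoic acid), the two phenols are masked as methoxymethyl (MOM) acetals, and the quinone ring (ring B: C1, C2, C3, C4, C4a, C8a) is cut at C1–C8a, C1–C2 and C3–C4.
- Enabling feature: ring B carries oxygen at C1 and C4 in a para relation, hydrogen at C3 and the branched chain at C2, and C8a is an unsubstituted ortho carbon of ring A. This is the pattern a Dötz benzannulation delivers from an aryl(methoxy)carbene chromium complex (C4, C4a, C8a), one CO ligand (C1) and a terminal alkyne (C3, C2), with the ring closing at C1–C8a.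
- Forward order: ring A enters as hydroquinone bis-MOM ether, which is ortho-lithiated and converted into the chromium carbene. The side chain is made as an enantiopure propargylic silyl ether. The annulation closes ring B, a cerium work-up gives the quinone, acid unmasks shikonin, and the esterification comes last.
- Stereochemistry: the single (R) centre comes from (R)-glycidyl 4-methoxybenzyl ether (chiral pool). The epoxide is opened at CH2, and no later step breaks a bond to this carbon.

Key step: step 8

Remark: the target is a naphthazarin whose two rings exchange quinone and hydroquinone character by fast tautomerism. Atom numbers refer to the drawn tautomer (side chain on C2 of the quinone ring), and the stereocentre is (R), the shikonin series.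

**Route**

Step 1
Reactants: 1 hydroquinone
Product: 2 1,4-bis(methoxymethoxy)benzene
Conditions: NaH (2.4 equiv), MOMCl (2.4 equiv), DMF, 0 °C → rt, Ar
Reagents that add atoms: chloromethyl methyl ether COCCl
Why: Williamson ether synthesis on the bis-phenoxide; the acetals are chosen because they direct the ortho-lithiation of step 2, should survive the organometallic and oxidative steps, and hydrolyse under mild acid in step 9.

Step 2
Reactants: 2 1,4-bis(methoxymethoxy)benzene
Product: 5 pentacarbonyl{[2,5-bis(methoxymethoxy)phenyl](methoxy)methylidene}chromium, via aryllithium 3 (not isolated), via lithium acylchromate 4 (not isolated)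
Conditions: n-BuLi, TMEDA, THF, 0 °C; Cr(CO)6, THF, 0 °C → rt; then MeOSO2CF3, CH2Cl2, 0 °C
Reagents that add atoms: hexacarbonylchromium O=C=[Cr](=C=O)(=C=O)(=C=O)(=C=O)=C=O; methyl trifluoromethanesulfonate COS(=O)(=O)C(F)(F)F
Why: Acetal-directed ortho-lithiation (all four ring hydrogens are equivalent) followed by the Fischer carbene synthesis, in which the aryllithium adds to a CO ligand of zerovalent chromium and the acylchromate is O-methylated by the hard methylating agent.

Step 3
Reactants: 6 (R)-glycidyl 4-methoxybenzyl ether
Product: 7 (2R)-1-[(4-methoxybenzyl)oxy]-5-methylhex-4-en-2-ol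
Conditions: Me2C=CHMgBr (1.5 equiv), CuI (10 mol %), THF, −40 → −10 °C
Reagents that add atoms: 2-methylprop-1-enylmagnesium bromide CC(C)=C[Mg]Br
Why: Copper-catalysed Grignard opening of a terminal epoxide by SN2 attack at the unsubstituted CH2, so the C–O stereocentre of the chiral-pool epoxide is untouched and becomes the (R)-carbinol carbon of the side chain.

Step 4
Reactants: 7 (2R)-1-[(4-methoxybenzyl)oxy]-5-methylhex-4-en-2-ol
Product: 8 (2R)-2-(tert-butyldimethylsilyloxy)-1-[(4-methoxybenzyl)oxy]-5-methylhex-4-ene
Conditions: TBSCl, imidazole, DMF, rt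
Reagents that add atoms: tert-butyldimethylsilyl chloride CC(C)(C)[Si](C)(C)Cl
Why: Standard silylation of the secondary alcohol (Corey conditions); the silyl ether should tolerate the carbene annulation and comes off together with the acetals in step 9.

Step 5
Reactants: 8 (2R)-2-(tert-butyldimethylsilyloxy)-1-[(4-methoxybenzyl)oxy]-5-methylhex-4-ene
Product: 9 (2R)-2-(tert-butyldimethylsilyloxy)-5-methylhex-4-en-1-ol
Conditions: DDQ, CH2Cl2/pH 7 buffer, 0 °C → rt
Reagents that add atoms: none
Why: Oxidative cleavage of the 4-methoxybenzyl ether by DDQ (hydride abstraction from the electron-rich benzylic position, then hydrolysis), which leaves the silyl ether and the trisubstituted alkene alone.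

Step 6
Reactants: 9 (2R)-2-(tert-butyldimethylsilyloxy)-5-methylhex-4-en-1-ol
Product: 10 (2R)-2-(tert-butyldimethylsilyloxy)-5-methylhex-4-enal
Conditions: Dess–Martin periodinane, CH2Cl2, 0 °C → rt
Reagents that add atoms: none
Why: Dess–Martin oxidation under neutral, non-aqueous conditions should give the α-silyloxy aldehyde without over-oxidation or epimerisation; it is used crude.

Step 7
Reactants: 10 (2R)-2-(tert-butyldimethylsilyloxy)-5-methylhex-4-enal
Product: 11 (3R)-3-(tert-butyldimethylsilyloxy)-6-methylhept-5-en-1-yne
Conditions: dimethyl (1-diazo-2-oxopropyl)phosphonate, K2CO3, MeOH, 0 °C → rt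
Reagents that add atoms: dimethyl (1-diazo-2-oxopropyl)phosphonate COP(=O)(OC)C(=[N+]=[N-])C(C)=O
Why: Seyferth–Gilbert homologation with the Ohira–Bestmann reagent converts the aldehyde into the terminal alkyne under mild carbonate conditions at low temperature, which should keep the α-stereocentre (now propargylic) intact.

Step 8
Reactants: 5 pentacarbonyl{[2,5-bis(methoxymethoxy)phenyl](methoxy)methylidene}chromium, 11 (3R)-3-(tert-butyldimethylsilyloxy)-6-methylhept-5-en-1-yne
Product: 14 5,8-bis(methoxymethoxy)-2-[(1R)-1-(tert-butyldimethylsilyloxy)-4-methylpent-3-enyl]naphthalene-1,4-dione, via naphthol tricarbonylchromium complex 12 (not isolated), via free 4-methoxy-1-naphthol 13 (not isolated)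
Conditions: 5 (1.5 equiv), THF, 55 °C, Ar; then (NH4)2Ce(NO3)6 (7 equiv), MeCN/H2O, 0 °C
Reagents that add atoms: water O
Why: Dötz benzannulation with oxidative work-up, the closest known reaction type being the reaction of aryl(alkoxy)carbene chromium complexes with terminal alkynes. Loss of one CO from 5 lets alkyne 11 bind and insert into the Cr=C bond with its unsubstituted carbon joining the carbene carbon, a CO ligand then inserts to give an η4-vinylketene, and ring B is closed by a thermal six-electron electrocyclisation in which the ketene carbon (C1) bonds to the free ortho carbon of the aryl ring (C8a), followed by tautomerisation to the naphthol complex 12. The ring is thus assembled in a [3+2+1] mode from three carbons of the carbene complex, the two alkyne carbons and one CO, and the bond made in the ring-closing event is the aryl–carbonyl bond C1–C8a. No stereocentre is formed, and the propargylic (R) centre of 11 is only a spectator under the neutral conditions. The step needs regioselectivity, which is secured sterically because the branched substituent of the terminal alkyne ends up next to the CO-derived carbon (C2 beside C1) and because the other ortho position of the aryl ring is blocked by an acetal oxygen. Tetravalent cerium then releases naphthol 13 from chromium and oxidises only its free para-methoxyphenol ring to the 1,4-quinone with loss of methanol, so the acetal-protected ring A should stay intact.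

Step 9
Reactants: 14 5,8-bis(methoxymethoxy)-2-[(1R)-1-(tert-butyldimethylsilyloxy)-4-methylpent-3-enyl]naphthalene-1,4-dione
Product: 15 shikonin, 5,8-dihydroxy-2-[(1R)-1-hydroxy-4-methylpent-3-enyl]naphthalene-1,4-dione
Conditions: HCl (3 M aq.), THF, 0 °C → rt
Reagents that add atoms: none
Why: Acid-catalysed acetal hydrolysis of the two aryl MOM ethers, which are activated by the electron-poor quinone-fused ring, with concurrent acid desilylation; the carbinol carbon sits on an electron-poor ring in either naphthazarin tautomer, so it should not ionise and keeps its (R) configuration.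

Step 10
Reactants: 16 3-hydroxy-3-methylbutanoic acid
Product: 17 3-acetoxy-3-methylbutanoic acid
Conditions: AcCl (3 equiv), CH2Cl2, 0 °C → rt; aqueous work-up
Reagents that add atoms: acetyl chloride CC(=O)Cl
Why: Acetylation of the tertiary alcohol by acetyl chloride, driven by loss of HCl; any mixed anhydride at the carboxyl group is hydrolysed on aqueous work-up.

Step 11
Reactants: 15 shikonin, 17 3-acetoxy-3-methylbutanoic acid
Product: 18 (1R)-1-(5,8-dihydroxy-1,4-dioxo-1,4-dihydronaphthalen-2-yl)-4-methylpent-3-enyl 3-acetoxy-3-methylbutanoate (target)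
Conditions: 17 (1.2 equiv), DCC (1.2 equiv), DMAP (0.1 equiv), CH2Cl2, 0 °C → rt
Reagents that add atoms: none
Why: Steglich esterification; the side-chain hydroxyl is far more nucleophilic than the two phenols, which are tied up in strong hydrogen bonds to the peri carbonyls, and acylation occurs at oxygen so the (R) centre is retained, while low temperature and catalytic DMAP should keep base-induced loss of acetic acid from the β-acetoxy acyl group small.

**Compound list**

1 | hydroquinone | Oc1ccc(O)cc1 | starting material
2 | 1,4-bis(methoxymethoxy)benzene | COCOc1ccc(OCOC)cc1 | intermediate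
3 | [2,5-bis(methoxymethoxy)phenyl]lithium | [Li]c1cc(OCOC)ccc1OCOC | intermediate (not isolated)
4 | lithium [2,5-bis(methoxymethoxy)benzoyl]pentacarbonylchromate | [Li+].[O-]C(c1cc(OCOC)ccc1OCOC)=[Cr](=C=O)(=C=O)(=C=O)(=C=O)=C=O | intermediate (not isolated)
5 | pentacarbonyl{[2,5-bis(methoxymethoxy)phenyl](methoxy)methylidene}chromium | COC(c1cc(OCOC)ccc1OCOC)=[Cr](=C=O)(=C=O)(=C=O)(=C=O)=C=O | intermediate
6 | (R)-glycidyl 4-methoxybenzyl ether, (2R)-2-{[(4-methoxybenzyl)oxy]methyl}oxirane | COc1ccc(COC[C@@H]2OC2)cc1 | starting material
7 | (2R)-1-[(4-methoxybenzyl)oxy]-5-methylhex-4-en-2-ol | COc1ccc(COC[C@H](O)CC=C(C)C)cc1 | intermediate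
8 | (2R)-2-(tert-butyldimethylsilyloxy)-1-[(4-methoxybenzyl)oxy]-5-methylhex-4-ene | COc1ccc(COC[C@H](O[Si](C)(C)C(C)(C)C)CC=C(C)C)cc1 | intermediate
9 | (2R)-2-(tert-butyldimethylsilyloxy)-5-methylhex-4-en-1-ol | OC[C@H](O[Si](C)(C)C(C)(C)C)CC=C(C)C | intermediate
10 | (2R)-2-(tert-butyldimethylsilyloxy)-5-methylhex-4-enal | O=C[C@H](O[Si](C)(C)C(C)(C)C)CC=C(C)C | intermediate
11 | (3R)-3-(tert-butyldimethylsilyloxy)-6-methylhept-5-en-1-yne | C#C[C@H](O[Si](C)(C)C(C)(C)C)CC=C(C)C | intermediate
12 | tricarbonyl(η6-arene)chromium complex of naphthol 13, metal on the new ring (SMILES gives the arene ligand and the Cr(CO)3 unit as two parts) | Oc1c([C@H](O[Si](C)(C)C(C)(C)C)CC=C(C)C)cc(OC)c2c(OCOC)ccc(OCOC)c12.O=C=[Cr](=C=O)=C=O | intermediate (not isolated)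
13 | 2-[(1R)-1-(tert-butyldimethylsilyloxy)-4-methylpent-3-enyl]-4-methoxy-5,8-bis(methoxymethoxy)naphthalen-1-ol | Oc1c([C@H](O[Si](C)(C)C(C)(C)C)CC=C(C)C)cc(OC)c2c(OCOC)ccc(OCOC)c12 | intermediate (not isolated)
14 | 5,8-bis(methoxymethoxy)-2-[(1R)-1-(tert-butyldimethylsilyloxy)-4-methylpent-3-enyl]naphthalene-1,4-dione | O=C1C([C@H](O[Si](C)(C)C(C)(C)C)CC=C(C)C)=CC(=O)c2c(OCOC)ccc(OCOC)c12 | intermediate
15 | shikonin, 5,8-dihydroxy-2-[(1R)-1-hydroxy-4-methylpent-3-enyl]naphthalene-1,4-dione | O=C1C([C@H](O)CC=C(C)C)=CC(=O)c2c(O)ccc(O)c12 | intermediate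
16 | 3-hydroxy-3-methylbutanoic acid | CC(C)(O)CC(=O)O | starting material
17 | 3-acetoxy-3-methylbutanoic acid | CC(=O)OC(C)(C)CC(=O)O | intermediate
18 | (1R)-1-(5,8-dihydroxy-1,4-dioxo-1,4-dihydronaphthalen-2-yl)-4-methylpent-3-enyl 3-acetoxy-3-methylbutanoate | CC(=O)OC(C)(C)CC(=O)O[C@H](CC=C(C)C)C1=CC(=O)c2c(O)ccc(O)c2C1=O | target

**Step count**

Total step count: 11. Longest linear sequence: 8 steps (steps 3, 4, 5, 6, 7, 8, 9 and 11, from 6).

**Steps most likely to fail**

Step 8. After alkyne insertion the vinylcarbene may fail to take up CO or may close in other ways (indene, furan or cyclobutenone channels). The regiochemistry of insertion may erode with the bulky branched alkyne, and the acetals may be lost during the acidic cerium work-up. The fallback builds ring A last instead of ring B; it sets out from 2 and comes back at 15.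
- Compound 2 is ortho-lithiated as in step 2 and the aryllithium is acylated with N-methoxy-N,4-dimethylpent-3-enamide to give 1-[2,5-bis(methoxymethoxy)phenyl]-4-methylpent-3-en-1-one F1.
- Asymmetric reduction with (+)-B-chlorodiisopinocampheylborane (THF, −25 °C) should give the (R)-carbinol F2, with the aryl group acting as the large substituent as in aryl alkyl ketones generally.
- Silylation (TBSCl, imidazole, DMF) should give the silyl ether F3.
- Oxidative cleavage of both acetals with (NH4)2Ce(NO3)6 in aqueous MeCN at 0 °C should give the side-chain benzoquinone F4.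
- Diels–Alder addition of 2,5-bis(trimethylsilyloxy)furan (made from succinic anhydride) to the unsubstituted C=C of F4, then loss of hexamethyldisiloxane from the oxygen-bridged adduct and enolisation, should give the naphthazarin directly at the right oxidation level as shikonin tert-butyldimethylsilyl ether F5.
- HF·pyridine (THF, 0 °C) then gives 15.

Step 9. Under aqueous acid the freed side-chain hydroxyl may add to the protonated trisubstituted alkene (tetrahydrofuran formation), or the three protecting groups may come off at unequal rates so that partly protected material accumulates. The fallback changes the order of events so that the hydroxyl is acylated before the naphthazarin is unmasked; it sets out from 14 and comes back at 18, bypassing steps 9 and 11.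
- HF·pyridine (pyridine, THF, 0 °C) removes only the silyl group to give the bis-acetal carbinol F6.
- Steglich esterification with 17 (DCC, cat. DMAP, CH2Cl2) gives the bis-acetal ester F7, in which the oxygen can no longer cyclise.
- The two acetals are then cleaved under aprotic conditions with Me3SiBr (CH2Cl2, −30 °C, then aqueous NaHCO3) to give 18.

Step 11. The activated β-acetoxy acyl group may lose acetic acid under base (E1cB elimination to the 3-methylbut-2-enoyl ester), and a phenol may be acylated in competition. The fallback installs the acyl group in two stages; it sets out from 15 and comes back at 18.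
- Compound 15 is esterified with 3-hydroxy-3-methylbutanoic acid 16 (DCC, cat. DMAP), which has no leaving group in the β-position, to give the β-hydroxy ester F8.
- Exhaustive acetylation (Ac2O, cat. Sc(OSO2CF3)3, MeCN, −20 °C) of the tertiary hydroxyl and of both phenols gives the triacetate F9.
- The two aryl acetates, activated by the peri carbonyls, are removed selectively with NH4OAc in aqueous MeOH to give 18.

Further compounds
F1 | step 8 | 1-[2,5-bis(methoxymethoxy)phenyl]-4-methylpent-3-en-1-one | COCOc1ccc(OCOC)c(c1)C(=O)CC=C(C)C
F2 | step 8 | (1R)-1-[2,5-bis(methoxymethoxy)phenyl]-4-methylpent-3-en-1-ol | COCOc1ccc(OCOC)c(c1)[C@H](O)CC=C(C)C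
F3 | step 8 | tert-butyl{(1R)-1-[2,5-bis(methoxymethoxy)phenyl]-4-methylpent-3-enyloxy}dimethylsilane | COCOc1ccc(OCOC)c(c1)[C@H](O[Si](C)(C)C(C)(C)C)CC=C(C)C
F4 | step 8 | 2-[(1R)-1-(tert-butyldimethylsilyloxy)-4-methylpent-3-enyl]-1,4-benzoquinone | O=C1C=CC(=O)C([C@H](O[Si](C)(C)C(C)(C)C)CC=C(C)C)=C1
F5 | step 8 | shikonin tert-butyldimethylsilyl ether, 2-[(1R)-1-(tert-butyldimethylsilyloxy)-4-methylpent-3-enyl]-5,8-dihydroxynaphthalene-1,4-dione | O=C1C([C@H](O[Si](C)(C)C(C)(C)C)CC=C(C)C)=CC(=O)c2c(O)ccc(O)c12
F6 | step 9 | 2-[(1R)-1-hydroxy-4-methylpent-3-enyl]-5,8-bis(methoxymethoxy)naphthalene-1,4-dione | O=C1C([C@H](O)CC=C(C)C)=CC(=O)c2c(OCOC)ccc(OCOC)c12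
F7 | step 9 | (1R)-1-[5,8-bis(methoxymethoxy)-1,4-dioxo-1,4-dihydronaphthalen-2-yl]-4-methylpent-3-enyl 3-acetoxy-3-methylbutanoate | CC(=O)OC(C)(C)CC(=O)O[C@H](CC=C(C)C)C1=CC(=O)c2c(OCOC)ccc(OCOC)c2C1=O
F8 | step 11 | (1R)-1-(5,8-dihydroxy-1,4-dioxo-1,4-dihydronaphthalen-2-yl)-4-methylpent-3-enyl 3-hydroxy-3-methylbutanoate | CC(C)(O)CC(=O)O[C@H](CC=C(C)C)C1=CC(=O)c2c(O)ccc(O)c2C1=O
F9 | step 11 | (1R)-1-(5,8-diacetoxy-1,4-dioxo-1,4-dihydronaphthalen-2-yl)-4-methylpent-3-enyl 3-acetoxy-3-methylbutanoate | CC(=O)OC(C)(C)CC(=O)O[C@H](CC=C(C)C)C1=CC(=O)c2c(OC(C)=O)ccc(OC(C)=O)c2C1=O
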